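Unit 1 is the chromanone with catechol ring B (O1, C2, C3, C4; benzo ring A, pyranone ring C). Unit 2 is the chromanone with 4-hydroxyphenyl ring E (doubly primed numbers; benzo ring D, pyranone ring F). The target is (2R,3S,2''S), 2,3-trans, joined C3–C8''.
Retrosynthetic cuts, in order: the seven O–benzyl bonds; the C2''–aryl bond to ring E; C4–C4a of ring C; the carboxyl carbon back to a vinyl group; O1–C8a; C2–C3; the C–B and C8''–alkenyl bonds of the ring D side chain.
Enabling feature: ring A is a 1,3,5-trioxygenated benzene whose two carbons ortho to O1 (future C4a and C8) are identical until C4–C4a exists, and C2–O1 is a benzylic aryl ether that can be made at oxygen, on the aryl side, without breaking any bond at C2.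
Forward order: ring F is built on ring D as a chromone; ring B and the C2–C3 bond come from an allylboration; ring A is attached through O1; ring C is closed by acylation; ring E is added to the chromone last; then global debenzylation.
Stereochemistry: C2 and C3 come from one chiral phosphoric acid-catalysed anti-allylboration (E-boronate gives anti, which maps onto 2,3-trans; the catalyst gives the absolute sense). C2'' comes from a chiral pyridine–oxazoline palladium catalyst.

Key step: step 12

Assumption: the facial preferences known for (R)-TRIP in allylboration (Re face of aryl aldehydes) and for the pyridine–oxazoline palladium catalyst (same enone face as in 3-substituted cyclohexenones, so the (R)-ligand gives the 2S-flavanone) are taken to hold for these substrates; if a test reaction shows the opposite sense, the antipodal catalyst is used.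

Step 1
Reactants: 1 2',4',6'-trihydroxyacetophenone
Product: 2 1-[2,4-bis(benzyloxy)-6-hydroxyphenyl]ethanone
Conditions: BnBr (2.05 equiv), K2CO3, DMF, rt
Reagents that add atoms: benzyl bromide, BrCc1ccccc1
Why: Williamson etherification in which the hydroxyl hydrogen-bonded to the acetyl carbonyl is the least nucleophilic, so two equivalents of benzyl bromide should alkylate the other two phenols selectively.

Step 2
Reactants: 2 1-[2,4-bis(benzyloxy)-6-hydroxyphenyl]ethanone
Product: 3 1-[4,6-bis(benzyloxy)-2-hydroxy-3-iodophenyl]ethanone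
Conditions: NIS (1.0 equiv), DMF, 0 °C to rt
Reagents that add atoms: N-iodosuccinimide, O=C1CCC(=O)N1I
Why: Electrophilic aromatic iodination, expected at the carbon ortho to the free chelated phenol (between OH and OBn), which becomes C8'' once that phenol oxygen has become O1''.

Step 3
Reactants: 3 1-[4,6-bis(benzyloxy)-2-hydroxy-3-iodophenyl]ethanone
Product: 5 5,7-bis(benzyloxy)-8-iodo-4H-chromen-4-one, via enaminone 4 (not isolated)
Conditions: Me2NCH(OMe)2, toluene, 90 °C; then conc. HCl, CH2Cl2, rt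
Reagents that add atoms: N,N-dimethylformamide dimethyl acetal, COC(OC)N(C)C
Why: Condensation of the methyl ketone with the amide acetal gives enaminone 4, and acid then promotes addition of the phenol oxygen to the β-carbon with loss of dimethylamine (enaminone route to 3-unsubstituted chromones), closing ring F as the chromone.

Step 4
Reactants: 5 5,7-bis(benzyloxy)-8-iodo-4H-chromen-4-one; 6 (E)-3-(tributylstannyl)prop-2-en-1-ol
Product: 7 5,7-bis(benzyloxy)-8-[(E)-3-hydroxyprop-1-en-1-yl]-4H-chromen-4-one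
Conditions: Pd(PPh3)4 (5 mol%), CuI (10 mol%), CsF (2 equiv), DMF, 45 °C
Reagents that add atoms: none
Why: Stille coupling on zerovalent palladium, with the CuI/CsF combination that helps doubly ortho-substituted aryl iodides, transfers the alkenyl group with retention of its E geometry and tolerates the free allylic alcohol.

Step 5
Reactants: 7 5,7-bis(benzyloxy)-8-[(E)-3-hydroxyprop-1-en-1-yl]-4H-chromen-4-one
Product: 8 5,7-bis(benzyloxy)-8-[(E)-3-(4,4,5,5-tetramethyl-1,3,2-dioxaborolan-2-yl)prop-1-en-1-yl]-4H-chromen-4-one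
Conditions: B2pin2 (1.5 equiv), [Pd(MeCN)4](BF4)2 (5 mol%), DMSO/MeOH, 40 °C
Reagents that add atoms: bis(pinacolato)diboron, CC1(C)OB(OC1(C)C)B1OC(C)(C)C(C)(C)O1
Why: Palladium-catalysed borylation of an allylic alcohol through an η3-allylpalladium intermediate, in which boron is delivered to the unsubstituted terminus so that the linear, E-configured γ-aryl allylboronate should result.

Step 6
Reactants: 8 5,7-bis(benzyloxy)-8-[(E)-3-(4,4,5,5-tetramethyl-1,3,2-dioxaborolan-2-yl)prop-1-en-1-yl]-4H-chromen-4-one; 9 3,4-bis(benzyloxy)benzaldehyde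
Product: 11 5,7-bis(benzyloxy)-8-[(1R,2S)-1-[3,4-bis(benzyloxy)phenyl]-1-hydroxybut-3-en-2-yl]-4H-chromen-4-one, via pinacol borate ester 10 (not isolated)
Conditions: (R)-3,3'-bis(2,4,6-triisopropylphenyl)-1,1'-binaphthyl-2,2'-diyl hydrogen phosphate [(R)-TRIP] (10 mol%), toluene, 4 Å MS, −30 °C to rt; aq. NaHCO3 work-up
Reagents that add atoms: none
Why: Chiral phosphoric acid-catalysed allylboration through a closed six-membered chair transition state: the E geometry of 8 places the γ-aryl group equatorial and so gives the anti relationship of the two new centres (C2 and C3 of unit 1), while the (R)-configured acid, bound to a boronate oxygen and to the formyl hydrogen, should direct attack to the Re face of 9 and thus set 1R and 2S.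

Step 7
Reactants: 12 5-bromoresorcinol
Product: 13 1,3-bis(benzyloxy)-5-bromobenzene
Conditions: BnBr (2.2 equiv), K2CO3, DMF, rt
Reagents that add atoms: benzyl bromide, BrCc1ccccc1
Why: Williamson etherification of both phenols.

Step 8
Reactants: 13 1,3-bis(benzyloxy)-5-bromobenzene
Product: 14 1,3-bis(benzyloxy)-5-iodobenzene
Conditions: NaI (2 equiv), CuI (5 mol%), trans-N,N'-dimethylcyclohexane-1,2-diamine (10 mol%), dioxane, 110 °C
Reagents that add atoms: sodium iodide, [Na+].[I-]
Why: Copper-catalysed aromatic Finkelstein halogen exchange, driven by the low solubility of NaBr in dioxane, supplies the aryl iodide, which couples with alcohols at lower temperature than the bromide.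

Step 9
Reactants: 11 5,7-bis(benzyloxy)-8-[(1R,2S)-1-[3,4-bis(benzyloxy)phenyl]-1-hydroxybut-3-en-2-yl]-4H-chromen-4-one; 14 1,3-bis(benzyloxy)-5-iodobenzene
Product: 15 5,7-bis(benzyloxy)-8-[(1R,2S)-1-[3,4-bis(benzyloxy)phenyl]-1-[3,5-bis(benzyloxy)phenoxy]but-3-en-2-yl]-4H-chromen-4-one
Conditions: 14 (2 equiv), CuI (20 mol%), 3,4,7,8-tetramethyl-1,10-phenanthroline (40 mol%), Cs2CO3 (2 equiv), toluene, 4 Å MS, 90 °C
Reagents that add atoms: none
Why: Ullmann-type copper-catalysed C–O coupling of a secondary alcohol with an aryl iodide: the new bond (O1–C8a) is made between the alkoxide oxygen and the aryl carbon, no bond at the carbinol carbon is broken, so C2 keeps its configuration and neither a benzylic cation nor a chalcone is involved.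

Step 10
Reactants: 15 5,7-bis(benzyloxy)-8-[(1R,2S)-1-[3,4-bis(benzyloxy)phenyl]-1-[3,5-bis(benzyloxy)phenoxy]but-3-en-2-yl]-4H-chromen-4-one
Product: 16 5,7-bis(benzyloxy)-8-[(1R,2R,3RS)-1-[3,4-bis(benzyloxy)phenyl]-1-[3,5-bis(benzyloxy)phenoxy]-3,4-dihydroxybutan-2-yl]-4H-chromen-4-one (C1 and C2 unchanged in space; the C2 descriptor changes by priority only)
Conditions: OsO4 (4 mol%), NMO (1.5 equiv), acetone/H2O, rt
Reagents that add atoms: osmium tetroxide, O=[Os](=O)(=O)=O; N-methylmorpholine N-oxide, C[N+]1([O-])CCOCC1; water, O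
Why: Catalytic OsO4 dihydroxylation with NMO as terminal oxidant, in which the monosubstituted vinyl group should react ahead of the electron-poor push–pull C2''=C3'' bond of the chromone; the configuration of the new carbinol is irrelevant because that carbon becomes the carboxyl carbon.

Step 11
Reactants: 16 5,7-bis(benzyloxy)-8-[(1R,2R,3RS)-1-[3,4-bis(benzyloxy)phenyl]-1-[3,5-bis(benzyloxy)phenoxy]-3,4-dihydroxybutan-2-yl]-4H-chromen-4-one
Product: 18 (2S,3R)-3-[3,4-bis(benzyloxy)phenyl]-3-[3,5-bis(benzyloxy)phenoxy]-2-[5,7-bis(benzyloxy)-4-oxo-4H-chromen-8-yl]propanoic acid, via aldehyde 17 (not isolated)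
Conditions: NaIO4, THF/pH 7 buffer, 0 °C; then NaClO2, NaH2PO4, 2-methyl-2-butene (excess), t-BuOH/H2O, 0 °C
Reagents that add atoms: sodium chlorite, [Na+].[O-]Cl=O
Why: Periodate glycol cleavage followed at once by chlorite (Pinnick) oxidation with an alkene scavenger for HOCl; the α-aryl β-aryloxy aldehyde 17 is kept cold, near neutral and unpurified so that enolisation, which would epimerise C3 or expel the aryloxide, is not given time.

Step 12
Reactants: 18 (2S,3R)-3-[3,4-bis(benzyloxy)phenyl]-3-[3,5-bis(benzyloxy)phenoxy]-2-[5,7-bis(benzyloxy)-4-oxo-4H-chromen-8-yl]propanoic acid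
Product: 20 (2R,3S)-5,7-bis(benzyloxy)-2-[3,4-bis(benzyloxy)phenyl]-3-[5,7-bis(benzyloxy)-4-oxo-4H-chromen-8-yl]chroman-4-one, via mixed trifluoroacetic anhydride 19 (not isolated)
Conditions: (CF3CO)2O (2 equiv), CH2Cl2, 0 °C to rt; aq. NaHCO3 quench
Reagents that add atoms: none
Why: The acid is converted by (CF3CO)2O into acyl trifluoroacetate 19, whose carbonyl carbon (future C4) is attacked by the ring A carbon ortho to O1 to give an arenium ion that rearomatises by loss of a proton and trifluoroacetate; the closest known reaction type is the trifluoroacetic anhydride-mediated intramolecular Friedel–Crafts acylation of 3-aryloxypropanoic acids to chroman-4-ones. Ring C closes in a six-membered mode (6-exo-trig at the acyl carbon) by electrophilic aromatic substitution at a position ortho to O1, ortho to one benzyloxy group and para to the other, so activated by all three oxygens. No stereocentre is created: C2 (R) and C3 (S) are carried over from the anti acid 18, whose relative configuration maps directly onto the 2,3-trans chromanone, which is also the thermodynamically preferred arrangement at the enolisable C3, so no separate equilibration is planned. Regioselectivity is not an issue because the two ring A carbons ortho to O1 are equivalent by symmetry until C4–C4a is formed, and the para carbon cannot be reached. The selectivities needed are ring A over ring B (a five-membered indanone closure onto a less nucleophilic catechol ether) and preservation of the C2–O1 bond; both rest on the high nucleophilicity of the phloroglucinol-type ring, which lets the closure run at 0 °C with only the released trifluoroacetic acid present, and on the adjacent acyl group, which disfavours ionisation at C2. The ring D chromone has no enolisable position and should be inert to these conditions.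

Step 13
Reactants: 20 (2R,3S)-5,7-bis(benzyloxy)-2-[3,4-bis(benzyloxy)phenyl]-3-[5,7-bis(benzyloxy)-4-oxo-4H-chromen-8-yl]chroman-4-one; 21 4-(benzyloxy)phenylboronic acid
Product: 22 (2R,3S)-5,7-bis(benzyloxy)-3-[(2S)-5,7-bis(benzyloxy)-2-[4-(benzyloxy)phenyl]-4-oxochroman-8-yl]-2-[3,4-bis(benzyloxy)phenyl]chroman-4-one
Conditions: 21 (3 equiv), Pd(OCOCF3)2 (10 mol%), (R)-4-tert-butyl-2-(pyridin-2-yl)-4,5-dihydrooxazole (12 mol%), NH4PF6 (30 mol%), H2O (5 equiv), ClCH2CH2Cl, 60 °C
Reagents that add atoms: none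
Why: Asymmetric conjugate addition of an arylboronic acid to a chromone on a cationic pyridine–oxazoline complex of divalent palladium (transmetalation, face-selective insertion of C2''=C3'' into the aryl–palladium bond, protonolysis of the palladium enolate), in which the catalyst and not the remote C2/C3 centres selects the chromone face, the (R)-ligand being expected to give 2''S.

Step 14
Reactants: 22 (2R,3S)-5,7-bis(benzyloxy)-3-[(2S)-5,7-bis(benzyloxy)-2-[4-(benzyloxy)phenyl]-4-oxochroman-8-yl]-2-[3,4-bis(benzyloxy)phenyl]chroman-4-one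
Product: 23 (2R,3S)-2-(3,4-dihydroxyphenyl)-5,7-dihydroxy-3-[(2S)-5,7-dihydroxy-2-(4-hydroxyphenyl)-4-oxochroman-8-yl]chroman-4-one (CNP0105436.2)
Conditions: H2 (1 atm), Pd/C (10 wt%), THF/MeOH, rt
Reagents that add atoms: none
Why: Hydrogenolysis of the seven benzyl aryl ethers over palladium on carbon under neutral conditions, which should leave the ketones, the two ring benzylic ethers (C2–O1 and C2''–O1'') and all three stereocentres untouched.

Compound list
1 | 2',4',6'-trihydroxyacetophenone | CC(=O)c1c(O)cc(O)cc1O | starting material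
2 | 1-[2,4-bis(benzyloxy)-6-hydroxyphenyl]ethanone | CC(=O)c1c(O)cc(OCc2ccccc2)cc1OCc1ccccc1 | intermediate
3 | 1-[4,6-bis(benzyloxy)-2-hydroxy-3-iodophenyl]ethanone | CC(=O)c1c(O)c(I)c(OCc2ccccc2)cc1OCc1ccccc1 | intermediate
4 | (E)-1-[4,6-bis(benzyloxy)-2-hydroxy-3-iodophenyl]-3-(dimethylamino)prop-2-en-1-one (not isolated) | CN(C)/C=C/C(=O)c1c(O)c(I)c(OCc2ccccc2)cc1OCc1ccccc1 | intermediate
5 | 5,7-bis(benzyloxy)-8-iodo-4H-chromen-4-one | O=c1ccoc2c(I)c(OCc3ccccc3)cc(OCc3ccccc3)c12 | intermediate
6 | (E)-3-(tributylstannyl)prop-2-en-1-ol | CCCC[Sn](CCCC)(CCCC)/C=C/CO | starting material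
7 | 5,7-bis(benzyloxy)-8-[(E)-3-hydroxyprop-1-en-1-yl]-4H-chromen-4-one | O=c1ccoc2c(/C=C/CO)c(OCc3ccccc3)cc(OCc3ccccc3)c12 | intermediate
8 | 5,7-bis(benzyloxy)-8-[(E)-3-(4,4,5,5-tetramethyl-1,3,2-dioxaborolan-2-yl)prop-1-en-1-yl]-4H-chromen-4-one | O=c1ccoc2c(/C=C/CB3OC(C)(C)C(C)(C)O3)c(OCc3ccccc3)cc(OCc3ccccc3)c12 | intermediate
9 | 3,4-bis(benzyloxy)benzaldehyde | O=Cc1ccc(OCc2ccccc2)c(OCc2ccccc2)c1 | starting material
10 | 5,7-bis(benzyloxy)-8-[(1R,2S)-1-[3,4-bis(benzyloxy)phenyl]-1-[(4,4,5,5-tetramethyl-1,3,2-dioxaborolan-2-yl)oxy]but-3-en-2-yl]-4H-chromen-4-one (not isolated) | O=c1ccoc2c1c(OCc1ccccc1)cc(OCc1ccccc1)c2[C@H](C=C)[C@@H](OB1OC(C)(C)C(C)(C)O1)c1ccc(OCc2ccccc2)c(OCc2ccccc2)c1 | intermediate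
11 | 5,7-bis(benzyloxy)-8-[(1R,2S)-1-[3,4-bis(benzyloxy)phenyl]-1-hydroxybut-3-en-2-yl]-4H-chromen-4-one (anti) | O=c1ccoc2c1c(OCc1ccccc1)cc(OCc1ccccc1)c2[C@H](C=C)[C@@H](O)c1ccc(OCc2ccccc2)c(OCc2ccccc2)c1 | intermediate
12 | 5-bromoresorcinol (5-bromobenzene-1,3-diol) | Oc1cc(O)cc(Br)c1 | starting material
13 | 1,3-bis(benzyloxy)-5-bromobenzene | Brc1cc(OCc2ccccc2)cc(OCc2ccccc2)c1 | intermediate
14 | 1,3-bis(benzyloxy)-5-iodobenzene | Ic1cc(OCc2ccccc2)cc(OCc2ccccc2)c1 | intermediate
15 | 5,7-bis(benzyloxy)-8-[(1R,2S)-1-[3,4-bis(benzyloxy)phenyl]-1-[3,5-bis(benzyloxy)phenoxy]but-3-en-2-yl]-4H-chromen-4-one | O=c1ccoc2c1c(OCc1ccccc1)cc(OCc1ccccc1)c2[C@H](C=C)[C@@H](Oc1cc(OCc2ccccc2)cc(OCc2ccccc2)c1)c1ccc(OCc2ccccc2)c(OCc2ccccc2)c1 | intermediate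
16 | 5,7-bis(benzyloxy)-8-[(1R,2R,3RS)-1-[3,4-bis(benzyloxy)phenyl]-1-[3,5-bis(benzyloxy)phenoxy]-3,4-dihydroxybutan-2-yl]-4H-chromen-4-one | O=c1ccoc2c1c(OCc1ccccc1)cc(OCc1ccccc1)c2[C@H](C(O)CO)[C@@H](Oc1cc(OCc2ccccc2)cc(OCc2ccccc2)c1)c1ccc(OCc2ccccc2)c(OCc2ccccc2)c1 | intermediate
17 | (2S,3R)-3-[3,4-bis(benzyloxy)phenyl]-3-[3,5-bis(benzyloxy)phenoxy]-2-[5,7-bis(benzyloxy)-4-oxo-4H-chromen-8-yl]propanal (not isolated) | O=c1ccoc2c1c(OCc1ccccc1)cc(OCc1ccccc1)c2[C@H](C=O)[C@@H](Oc1cc(OCc2ccccc2)cc(OCc2ccccc2)c1)c1ccc(OCc2ccccc2)c(OCc2ccccc2)c1 | intermediate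
18 | (2S,3R)-3-[3,4-bis(benzyloxy)phenyl]-3-[3,5-bis(benzyloxy)phenoxy]-2-[5,7-bis(benzyloxy)-4-oxo-4H-chromen-8-yl]propanoic acid | O=c1ccoc2c1c(OCc1ccccc1)cc(OCc1ccccc1)c2[C@H](C(=O)O)[C@@H](Oc1cc(OCc2ccccc2)cc(OCc2ccccc2)c1)c1ccc(OCc2ccccc2)c(OCc2ccccc2)c1 | intermediate
19 | (2S,3R)-3-[3,4-bis(benzyloxy)phenyl]-3-[3,5-bis(benzyloxy)phenoxy]-2-[5,7-bis(benzyloxy)-4-oxo-4H-chromen-8-yl]propanoic trifluoroacetic anhydride (not isolated) | O=c1ccoc2c1c(OCc1ccccc1)cc(OCc1ccccc1)c2[C@H](C(=O)OC(=O)C(F)(F)F)[C@@H](Oc1cc(OCc2ccccc2)cc(OCc2ccccc2)c1)c1ccc(OCc2ccccc2)c(OCc2ccccc2)c1 | intermediate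
20 | (2R,3S)-5,7-bis(benzyloxy)-2-[3,4-bis(benzyloxy)phenyl]-3-[5,7-bis(benzyloxy)-4-oxo-4H-chromen-8-yl]chroman-4-one (2,3-trans) | O=c1ccoc2c1c(OCc1ccccc1)cc(OCc1ccccc1)c2[C@@H]1C(=O)c2c(OCc3ccccc3)cc(OCc3ccccc3)cc2O[C@H]1c1ccc(OCc2ccccc2)c(OCc2ccccc2)c1 | intermediate
21 | 4-(benzyloxy)phenylboronic acid | OB(O)c1ccc(OCc2ccccc2)cc1 | starting material
22 | (2R,3S)-5,7-bis(benzyloxy)-3-[(2S)-5,7-bis(benzyloxy)-2-[4-(benzyloxy)phenyl]-4-oxochroman-8-yl]-2-[3,4-bis(benzyloxy)phenyl]chroman-4-one | O=C1C[C@@H](c2ccc(OCc3ccccc3)cc2)Oc2c1c(OCc1ccccc1)cc(OCc1ccccc1)c2[C@@H]1C(=O)c2c(OCc3ccccc3)cc(OCc3ccccc3)cc2O[C@H]1c1ccc(OCc2ccccc2)c(OCc2ccccc2)c1 | intermediate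
23 | (2R,3S)-2-(3,4-dihydroxyphenyl)-5,7-dihydroxy-3-[(2S)-5,7-dihydroxy-2-(4-hydroxyphenyl)-4-oxochroman-8-yl]chroman-4-one | O=C1C[C@@H](c2ccc(O)cc2)Oc2c1c(O)cc(O)c2[C@@H]1C(=O)c2c(O)cc(O)cc2O[C@H]1c1ccc(O)c(O)c1 | target

Total step count: 14. Longest linear sequence: 12 steps (steps 1–6 and 9–14, from 1); steps 7 and 8 form the short ring A branch.

Steps most likely to fail

Step 9. The hindered secondary benzylic alkoxide may couple too slowly, so that reduction of the aryl iodide, oxidation of the carbinol to the ketone, or base-induced degradation of the chromone at 90 °C takes over. The fallback sets out from 14 and 11 and comes back at 15; it replaces copper catalysis by metal-free aryl transfer from trivalent iodine at room temperature. Iodide 14 would be oxidised with mCPBA and TsOH·H2O in MeCN to 1,3-bis(benzyloxy)-5-[hydroxy(tosyloxy)-λ3-iodanyl]benzene F1, which would be condensed in the same flask with 1,3,5-trimethoxybenzene to [3,5-bis(benzyloxy)phenyl](2,4,6-trimethoxyphenyl)iodonium tosylate F2. The sodium alkoxide of 11 (NaH, toluene, rt) would then be arylated by F2 through ligand coupling at iodine, the electron-rich trimethoxyphenyl group staying on iodine, to give 15 with the carbinol centre again untouched.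

Step 12. The trifluoroacetic acid released may ionise the C2–O1 benzylic ether (loss of the C2 configuration or cleavage of the aryl ether), or the activated acyl group may be diverted to ring B (indanone) while ring A is trifluoroacetylated. The fallback sets out from 16 and comes back at 20; it closes the same C4–C4a bond at the aldehyde oxidation level, so that neither the anhydride nor a strong protic acid is needed. Diol 16 would be cleaved with NaIO4 as in step 11 to aldehyde 17, which would undergo intramolecular Friedel–Crafts hydroxyalkylation of ring A under a mild Lewis acid (MgBr2·OEt2, CH2Cl2, −40 to 0 °C) to give 5,7-bis(benzyloxy)-8-[(2R,3R,4RS)-5,7-bis(benzyloxy)-2-[3,4-bis(benzyloxy)phenyl]-4-hydroxychroman-3-yl]-4H-chromen-4-one F3 (C2 and C3 arranged in space as in 20). Oxidation of this benzylic alcohol with Dess–Martin periodinane (CH2Cl2, NaHCO3, 0 °C) would deliver 20.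

Step 13. The electron-rich, hindered 5,7-dialkoxychromone may insert too slowly into the aryl–palladium bond, so that protodeboronation and homocoupling of 21 consume the boronic acid, or the chiral catalyst may give insufficient facial discrimination. The fallback sets out from 20 and 21 and comes back at 22; it gives up catalyst control and relies on separation. The addition would be run with the more active achiral complex of Pd(OCOCF3)2 and 2,2'-bipyridine (aqueous ClCH2CH2Cl, 60 °C), which should give 22 together with its C2'' epimer, (2R,3S)-5,7-bis(benzyloxy)-3-[(2R)-5,7-bis(benzyloxy)-2-[4-(benzyloxy)phenyl]-4-oxochroman-8-yl]-2-[3,4-bis(benzyloxy)phenyl]chroman-4-one F4. Because unit 1 is a single enantiomer, the two are diastereomers and would be separated by chromatography or crystallisation before step 14.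

Further compounds
F1 | step 9 | 1,3-bis(benzyloxy)-5-[hydroxy(tosyloxy)-λ3-iodanyl]benzene | Cc1ccc(S(=O)(=O)OI(O)c2cc(OCc3ccccc3)cc(OCc3ccccc3)c2)cc1
F2 | step 9 | [3,5-bis(benzyloxy)phenyl](2,4,6-trimethoxyphenyl)iodonium tosylate | COc1cc(OC)c([I+]c2cc(OCc3ccccc3)cc(OCc3ccccc3)c2)c(OC)c1.Cc1ccc(S(=O)(=O)[O-])cc1
F3 | step 12 | 5,7-bis(benzyloxy)-8-[(2R,3R,4RS)-5,7-bis(benzyloxy)-2-[3,4-bis(benzyloxy)phenyl]-4-hydroxychroman-3-yl]-4H-chromen-4-one | O=c1ccoc2c1c(OCc1ccccc1)cc(OCc1ccccc1)c2[C@@H]1C(O)c2c(OCc3ccccc3)cc(OCc3ccccc3)cc2O[C@H]1c1ccc(OCc2ccccc2)c(OCc2ccccc2)c1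
F4 | step 13 | (2R,3S)-5,7-bis(benzyloxy)-3-[(2R)-5,7-bis(benzyloxy)-2-[4-(benzyloxy)phenyl]-4-oxochroman-8-yl]-2-[3,4-bis(benzyloxy)phenyl]chroman-4-one | O=C1C[C@H](c2ccc(OCc3ccccc3)cc2)Oc2c1c(OCc1ccccc1)cc(OCc1ccccc1)c2[C@@H]1C(=O)c2c(OCc3ccccc3)cc(OCc3ccccc3)cc2O[C@H]1c1ccc(OCc2ccccc2)c(OCc2ccccc2)c1
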